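The numbers stand for no real mixture; what happens was integrated by code.

Dosing leaves the substrate in zeta younger at work-up than the substrate in alpha, and on a repeat that age is what I watch.

    substrate → open intermediate (k1 = 0.0659 /s)
    open intermediate → target (k2 = 0.0502 /s)
    open intermediate → side product A (k3 = 0.00686 /s)
    open intermediate + capture agent → trapped intermediate (k4 = 67.6 /M/s)
    substrate + target → side product B (k5 = 1.28 /M/s)

| flask | substrate | capture agent | time | remark |
|---|---|---|---|---|
| alpha | 10 mM | 3.00 mM | 40 s | everything together in a closed stirred flask, run for 40 s |
| beta | 10 mM | 3.00 mM | 40 s | a tube with plug flow, the mixed feed as stated, residence time 40 s |
| theta | 10 mM | 3.00 mM |  | one stirred flow tank at steady state, fed with the mixture as stated, mean residence time 40 s |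
| zeta | 10 mM (fed, over 32.0 s) | 3.00 mM | 40 s | a stirred flask in which substrate is dosed at a steady rate over 32.0 s without added volume, worked up at 40 s |

- the set-up with the highest amount of open intermediate at the outlet or at the end, in percent of the substrate put in ("none" if the first two lie within 2 percentage points) (alpha / beta / theta / zeta / none)
- amount of open intermediate at the outlet or at the end, in percent of the substrate put in, alpha
- amount of open intermediate at the outlet or at the end, in percent of the substrate put in, beta
- amount of open intermediate at the outlet or at the end, in percent of the substrate put in, theta
- amount of open intermediate at the outlet or at the end, in percent of the substrate put in, zeta

- in percentages every species weighs as the substrate in it: one side product B counts as two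
- the stated concentrations are those of everything mixed, before any reaction; amounts are the same in each set-up
- the feed brings no volume worth counting
- run time (alpha): 40 s

I replace the steady feed by its mean and treat zeta as charged whole at mid-feed. That gives 24.0 s, the mean age of the charge, meaning the time the average substrate has spent in the flask at work-up. The error is easy to check. Substrate decay over the mean age leaves 20.6%, while averaging the true feed leaves 24.6%, so the mean runs low by 4 percentage points.

Now I turn the question round. In this picture alpha and zeta sit on one curve of open intermediate, so for alpha to beat zeta the mean age would have to lie before the top of that curve, where making still exceeds drain. Open intermediate drains to target and side product A at 0.0571 /s, and I neglect the loss of substrate with target. Without capture agent, a whole charge gives 36.2% at the mean age. Capture agent is the limiting reagent, its charge being smaller than the substrate's. At its full charge capture takes open intermediate faster than drain does, so in my reckoning the charge of capture agent comes off open intermediate at 5.41 s of substrate age, when substrate has delivered that amount, which costs 10.4% by the mean age. So I commit to 25.8% for zeta. At the mean age, in this reckoning, making is 0.136 mM/s and drain is 0.147 mM/s, so drain is larger and my curve is already past its top.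

At 40 s the same sum gives 22.7% less 4.17%, which is 18.5% for alpha and 18.5% for beta, whose residence time equals alpha's run. For theta, I take the converted substrate less the capture charge and share the rest between outflow and drain, which gives 12.9%. My winner is zeta.

The forecast gives 16.3% for alpha, 16.3% for beta, 14.1% for theta and 24% for zeta, also naming zeta, with alpha lower than my figure, beta lower, zeta lower and theta higher, on the ground: “Dosing delays formation”.

The simulation gives 16.4% for alpha, 16.4% for beta, 14.1% for theta and 22.4% for zeta, so the winner is zeta. At work-up zeta still holds 24.0% of its substrate, against the 20.6% from the mean age. The neighbour of zeta charged with 1.8 mM of capture agent has the same mean age, so I reckon 30.8% of open intermediate for it, and it holds 27.1%.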